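## Structural features

Atom numbers follow the 1,3-benzodioxol-5-one skeleton of the target (O1, C2, O3, C3a, C4, C5, C6, C7, C7a). The target is a six-membered carbocycle (C3a–C4–C5–C6–C7–C7a) fused along C3a–C7a to a 1,3-dioxolane (O1, C2, O3). The unit O3–C3a=C4–C5=O is a vinylogous ester, that is, the enol of a cyclohexane-1,3-dione tied back through the C2 methylene to the tertiary oxygen on C7a, so the dioxolane is also a formaldehyde acetal. There are three stereocentres: the oxygenated quaternary C7a (R), the side-chain methine directly attached to it (S, carrying methyl and 3,4,5-trimethoxybenzyl), and C6 (R, allyl), which stands 1,3 to C7a across C7 with the allyl group cis to O1. The fragile points are the acetal/vinylogous ester (acid), the C6–H next to the C5 carbonyl (base), the terminal alkene and the electron-rich arene (electrophilic oxidants, alkene-isomerising metals), and the tertiary α-ketol that exists before the bridge is closed. The real difficulty is the oxygenated quaternary C7a flanked by a stereogenic methine, its relation to the remote C6, and the closure of an acid-labile bridge on an ambident dione. The key step exploits the 1,5-relationship of C5 and C3a through C6–C7–C7a with C4 between them: the carbocycle is the Robinson-type union of a C5–C6 aldehyde unit carrying the allyl group and a four-carbon vinyl ketone unit C4–C3a–C7a–C7 carrying the side chain.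

## Logic of the disconnections

**18 ⇒ 16.** The two C–O bonds of C2 (O1–C2 and O3–C2) are cut. The bridge is a formaldehyde acetal spanning a tertiary alcohol and an enol, so removing it exposes 16, in which the vinylogous ester is simply a 1,3-dione. The bicycle becomes a monocycle and the acid-labile group is placed last. The forward step must alkylate the oxygen on C3a and not C4 or the oxygen on C5, with a base too weak to epimerise C6.

**16 ⇒ 15 ⇒ 13.** The C5 carbonyl is traced back through the C5 alcohol of 15 and the C5–B bond of 14 to the enone 13; the bond cut is C5–O. C5 is the β-carbon of the enone in 13, so oxygen can be delivered there by conjugate addition of a boryl nucleophile and oxidation. An acidic, ambident dione is replaced by a plain enone. The forward steps must leave the terminal alkene, the arene and the free tertiary hydroxyl alone.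

**13 ⇒ 11.** The C7a–O1 bond is cut. C7a is the α′-carbon of the C3a ketone, so the oxygen can arrive as an electrophile on the tetrasubstituted enolate 12. The oxygenated quaternary centre is reduced to an epimerisable methine. The forward step needs α′-selective enolisation and oxygen delivery to the face syn to the C6 allyl group.

**11 ⇒ 8 + 9 (key).** C6–C7 and C4=C5 are cut. The enone is an aldol retron and the C3a/C5 1,5-relationship a Michael retron; C6 becomes the α-carbon of an aldehyde, so it can be set by amine catalysis and the allyl group arrives ready-made in 9. The ring and the C6 stereocentre are removed and one fragment is commercial. The enamine must add to a hindered 1,1-disubstituted enone faster than 9 condenses with itself, and 10 must close before C6 epimerises.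

**8 ⇒ 7 ⇒ 6 ⇒ 5.** The acetyl C–CH3 bond (7 ⇒ 6) and the exocyclic C=CH2 bond (6 ⇒ 5) are cut. The methylene is put on an aldehyde that has only one α-carbon; the alternative, methylenating a methyl ketone with two enolisable sides, would be regiochemically ambiguous. This leaves a linear aldehyde with one stereocentre. The forward steps need 1,2-addition to the enal and a neutral oxidation, so the exocyclic alkene does not migrate toward the stereocentre.

**5 ⇒ 4 ⇒ 3.** The C3–H bond is cut. The stereocentre is β to the carbonyl, the retron of an asymmetric conjugate reduction. The only stereocentre of the fragment disappears into a prochiral enoate. The forward step needs geometrically pure 3 and face-selective hydride delivery.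

**3 ⇒ 1 + 2.** The C2=C3 double bond is cut by a phosphonate olefination, giving two commercial materials. The forward step must favour the E isomer and must not let the double bond drift toward the arene.

## Other disconnections considered

**Alternative 1:** The cut removes O1–C2 and O3–C3a and leads back to the para-quinol A1 and a formaldehyde source. In the forward step a chiral phosphoric acid would mediate hemiacetal formation at the tertiary hydroxyl of A1, and the hemiacetal oxygen would add to one enone β-carbon to give the cis-fused dioxolane enone A2.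
- In favour: the dioxolane, the oxygenated C7a and the C5 carbonyl arrive in one catalytic step from a flat dienone. No ambident dione has to be bridged, and on this point the alternative is the better plan. On paper A2 needs only a conjugate reduction with C6 allylation and a C3a–C4 dehydrogenation, so on step economy it is at least the equal.
- Against: A1 already carries the side-chain stereocentre, so its two enone arms are diastereotopic and the acid has to be matched to that centre. The hindered tertiary hydroxyl and the unsubstituted hemiacetal make the cascade slow. A2 is a β-alkoxy ketone, so the C4 enolate needed for the dehydrogenation can expel O3. The C3a centre made by the catalyst is lost in the target.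
- Comparison: structurally it installs heteroatoms first and the allyl carbon last, the reverse of the chosen plan. Mechanistically C6 would be set by substrate-controlled enolate allylation 1,3 to C7a, whereas the chosen plan sets C6 by a catalyst of predictable sense. For C7a neither plan is clearly superior.

**Alternative 2:** The cut is C5–C6. In the forward step a carbene from a chiral triazolium salt would convert the aldehyde of the dioxolane aldehyde–enoate A3 into an acyl anion equivalent that adds to the enoate β-carbon (6-exo-trig) and gives the keto ester A4.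
- In favour: the ring closure is intramolecular and catalyst-controlled at C6, and C5 arrives at the ketone level. As a ring-forming event it is the equal of, or more dependable than, the hindered intermolecular Michael addition of the chosen plan.
- Against: A3 needs the cis-dioxolane with the quaternary C7a, C3a and the side-chain centre assembled acyclically beforehand. Its aldehyde has a β-alkoxy group that can eliminate under the basic carbene conditions. A4 still requires conversion of the ester arm into allyl in the presence of the C5 ketone and the same risky C3a–C4 dehydrogenation.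
- Comparison: structurally the hard C7a problem is moved into the substrate synthesis and not solved. Mechanistically it is sound. On step economy it is clearly the longest of the four plans.

**Alternative 3:** The cut is C7–C7a, followed later by C4–C5. In the forward step SmI2 (divalent samarium) would reduce the α-ketal ketone A5 to a ketyl that adds to the methylene of the acrylate A6; the samarium enolate is protonated at C6 and the alkoxide lactonises to A7. Ketal hydrolysis and an intramolecular Claisen acylation of the methyl ketone on the lactone carbonyl would then open the lactone and join the chosen route at 16.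
- In favour: C7a arrives with its oxygen, so no enolate hydroxylation is needed, and the hindered Michael addition is avoided. The plan is convergent and should reach 16 in no more steps than the chosen route, so on step economy it is the equal or slightly better.
- Against: C7a would be set by 1,2-induction from the side-chain centre in competition with samarium chelation by the ketal oxygens, with uncertain direction. C6 would be set by an uncontrolled enolate protonation, correctable only if the needed lactone epimer is the more stable one. The stereocentre of A5 is α to the ketone and can racemise. The α-substituted acrylate is a slow ketyl acceptor, and the Claisen product carries a hindered alkoxide that can revert.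
- Comparison: structurally it maps well onto 16. Mechanistically it relies on substrate control at two centres where the chosen plan uses a catalyst for C6 and a chiral oxidant for C7a.

Key step: step 7

**Assumptions**
- Step 2: (R)-DTBM-SEGPHOS is written as the ligand enantiomer assumed to deliver hydride to the Re face of C3 of 3; if a first run shows the opposite sense, the (S)-ligand is used.
- Step 8: the (−)-enantiomer of the oxaziridine is written as the one assumed to be matched with the substrate bias; both enantiomers are available and the choice is fixed by one trial with each.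

## Route

Step 1
Reactants: 1 1-(3,4,5-trimethoxyphenyl)propan-2-one; 2 triethyl phosphonoacetate
Product: 3 ethyl (2E)-3-methyl-4-(3,4,5-trimethoxyphenyl)but-2-enoate
Conditions: 2 (1.2 equiv), NaH (1.1 equiv), THF, 0 °C → rt; E isomer separated on silica
Reagents that add atoms: none
Why: Horner–Wadsworth–Emmons olefination of a methyl ketone; the ester should end up trans to the larger benzylic arm, and keeping the base below the amount of phosphonate guards against drift of the double bond toward the arene.

Step 2
Reactants: 3 ethyl (2E)-3-methyl-4-(3,4,5-trimethoxyphenyl)but-2-enoate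
Product: 4 ethyl (3S)-3-methyl-4-(3,4,5-trimethoxyphenyl)butanoate
Conditions: Cu(OAc)2·H2O (3 mol%), (R)-DTBM-SEGPHOS (3 mol%), (EtO)2MeSiH (2 equiv), tBuOH (2 equiv), toluene, 0 °C → rt
Reagents that add atoms: none
Why: Asymmetric conjugate reduction by a ligated CuH formed from the divalent copper acetate and the silane; the bisphosphine pocket should direct hydride to the Re face of C3 of the E-enoate, which corresponds to 3S, and tBuOH releases the ester from the silyl ketene acetal.

Step 3
Reactants: 4 ethyl (3S)-3-methyl-4-(3,4,5-trimethoxyphenyl)butanoate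
Product: 5 (3S)-3-methyl-4-(3,4,5-trimethoxyphenyl)butanal
Conditions: iBu2AlH (1.05 equiv), CH2Cl2, −78 °C; aq. KNaC4H4O6
Reagents that add atoms: none
Why: Partial reduction of an ester; the tetrahedral aluminium hemiacetal is stable at −78 °C and gives the aldehyde only on work-up, and the β-stereocentre is not acidic.

Step 4
Reactants: 5 (3S)-3-methyl-4-(3,4,5-trimethoxyphenyl)butanal
Product: 6 (3S)-3-methyl-2-methylidene-4-(3,4,5-trimethoxyphenyl)butanal
Conditions: 37% aq. CH2O (1.2 equiv), pyrrolidine (10 mol%), EtCO2H (10 mol%), iPrOH, 45 °C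
Reagents that add atoms: formaldehyde C=O
Why: Amine–acid catalysed α-methylenation (Mannich addition of the enamine to the formaldehyde iminium ion, then elimination of the amine); the aldehyde has a single α-carbon, so the methylene can only enter at C2, and the tertiary allylic C–H of the product is only vinylogously acidic under this mild salt.

Step 5
Reactants: 6 (3S)-3-methyl-2-methylidene-4-(3,4,5-trimethoxyphenyl)butanal
Product: 7 (2RS,4S)-4-methyl-3-methylidene-5-(3,4,5-trimethoxyphenyl)pentan-2-ol
Conditions: MeMgBr (1.2 equiv), THF, −78 → 0 °C; aq. NH4Cl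
Reagents that add atoms: methylmagnesium bromide C[Mg]Br
Why: Grignard 1,2-addition to an α-substituted enal, for which carbonyl attack is strongly preferred over conjugate addition; the carbinol epimers are both used because the centre is oxidised next.

Step 6
Reactants: 7 (2RS,4S)-4-methyl-3-methylidene-5-(3,4,5-trimethoxyphenyl)pentan-2-ol
Product: 8 (4S)-4-methyl-3-methylidene-5-(3,4,5-trimethoxyphenyl)pentan-2-one, also named 3-[(2S)-1-(3,4,5-trimethoxyphenyl)propan-2-yl]but-3-en-2-one
Conditions: DMP (1.2 equiv), CH2Cl2, 0 °C → rt; used at once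
Reagents that add atoms: none
Why: Hypervalent iodine oxidation of a secondary allylic alcohol under neutral conditions, which should keep the exocyclic alkene from moving into conjugation with the stereocentre; the enone is used promptly because α-methylene ketones dimerise on standing.

Step 7
Reactants: 8 (4S)-4-methyl-3-methylidene-5-(3,4,5-trimethoxyphenyl)pentan-2-one; 9 pent-4-enal
Product: 11 (4R,6R)-4-(prop-2-en-1-yl)-6-[(2S)-1-(3,4,5-trimethoxyphenyl)propan-2-yl]cyclohex-2-en-1-one, via keto-aldehyde 10 (not isolated)
Conditions: 9 (3 equiv), (S)-2-[diphenyl(trimethylsilyloxy)methyl]pyrrolidine (20 mol%), ethyl 3,4-dihydroxybenzoate (20 mol%), neat, 4 °C → rt; excess 9 evaporated; then (Bn2NH2)(O2CCF3) (30 mol%), toluene, 50 °C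
Reagents that add atoms: none
Why: The secondary amine condenses with 9 to the E-anti enamine, whose α-carbon (C6) adds to the unsubstituted methylene (C7) of 8 while the catechol co-catalyst activates the enone by hydrogen bonding; hydrolysis releases keto-aldehyde 10 and the catalyst. The closest known reaction type is the diarylprolinol silyl ether catalysed Michael addition of aldehydes to simple vinyl ketones followed by aldol condensation to 4-substituted cyclohex-2-enones, a Robinson-type annulation, and the α-branch of 8 is the only departure from it. In the second stage the ammonium salt activates the aldehyde and the methyl ketone enol (C4) attacks C5 in a 6-(enolendo)-exo-trig closure, after which elimination gives the C4=C5 enone; closure through C7a or through the aldehyde enol would give four-membered rings and is excluded. C6 is controlled by the catalyst: the C(Ph)2OSiMe3 group shields the Re face of the enamine α-carbon, so bond formation on the Si face gives 6R in target numbering (4R in 11). C7a is not controlled in the Michael step but is epimerisable next to the ketone and should settle as the cis, diequatorial isomer; its configuration is erased in step 8 in any case. The step needs cross-Michael addition to win over self-aldolisation of 9, which the bulky silyl ether catalyst and the excess of the cheap aldehyde favour, and it needs the side-chain centre of 8 to stay intact, which holds because the hindered catalyst does not condense with the ketone and no strong base is present. Ring closure under a weakly acidic ammonium salt, not hydroxide, is chosen so that C6 in 10 does not epimerise.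

Step 8
Reactants: 11 (4R,6R)-4-(prop-2-en-1-yl)-6-[(2S)-1-(3,4,5-trimethoxyphenyl)propan-2-yl]cyclohex-2-en-1-one
Product: 13 (4R,6R)-6-hydroxy-4-(prop-2-en-1-yl)-6-[(2S)-1-(3,4,5-trimethoxyphenyl)propan-2-yl]cyclohex-2-en-1-one, via potassium dienolate 12 (not isolated)
Conditions: KN(SiMe3)2 (1.15 equiv), THF, −78 °C; then (−)-(camphorsulfonyl)oxaziridine (1.5 equiv), −78 → −50 °C; aq. NH4Cl
Reagents that add atoms: (−)-(camphorsulfonyl)oxaziridine, from (1R)-(−)-camphor-10-sulfonic acid, CC1(C)[C@H]2CC[C@@]13CS(=O)(=O)N4O[C@]34C2
Why: Kinetic deprotonation at the α′-methine gives the cross-conjugated dienolate 12, whose C7a attacks the electrophilic oxygen of the N-sulfonyloxaziridine (enolate hydroxylation). With the side-chain C–H eclipsing the enolate double bond (allylic 1,3-strain) the methyl group lies on the face syn to the C6 allyl group and the aryl-bearing arm on the other, so oxygen should arrive syn to the allyl group, and the matched enantiomer of the chiral oxidant reinforces this modest bias to give 7aR in target numbering (6R in 13).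

Step 9
Reactants: 13 (4R,6R)-6-hydroxy-4-(prop-2-en-1-yl)-6-[(2S)-1-(3,4,5-trimethoxyphenyl)propan-2-yl]cyclohex-2-en-1-one
Product: 15 (2R,4R,5RS)-2,5-dihydroxy-4-(prop-2-en-1-yl)-2-[(2S)-1-(3,4,5-trimethoxyphenyl)propan-2-yl]cyclohexan-1-one, via β-boryl ketone 14 (not isolated)
Conditions: CuCl (5 mol%), NaOtBu (10 mol%), DPEphos (5 mol%), B2pin2 (1.2 equiv), MeOH (2 equiv), THF, rt; then NaBO3·4H2O, THF/H2O, rt
Reagents that add atoms: sodium perborate [Na+].[O-]OB=O (oxygen of the C5 hydroxyl); bis(pinacolato)diboron CC1(C)OB(OC1(C)C)B1OC(C)(C)C(C)(C)O1 (boron held only in 14)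
Why: Copper-catalysed conjugate borylation: the Cu–Bpin species adds boron to the enone β-carbon C5 and MeOH protonates the copper enolate, while the unactivated terminal alkene is inert under these conditions. Perborate then oxidises the C–B bond with retention; the C5 configuration (expected mainly trans to the allyl group) is irrelevant because the centre becomes a carbonyl in step 10.

Step 10
Reactants: 15 (2R,4R,5RS)-2,5-dihydroxy-4-(prop-2-en-1-yl)-2-[(2S)-1-(3,4,5-trimethoxyphenyl)propan-2-yl]cyclohexan-1-one
Product: 16 (4R,6R)-4-hydroxy-6-(prop-2-en-1-yl)-4-[(2S)-1-(3,4,5-trimethoxyphenyl)propan-2-yl]cyclohexane-1,3-dione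
Conditions: IBX (2.5 equiv), EtOAc, 75 °C
Reagents that add atoms: none
Why: Hypervalent iodine oxidation of a β-hydroxy ketone to the β-diketone; the tertiary α-ketol cannot be oxidised, and IBX in hot EtOAc is chosen to avoid over-oxidation at C4 of the acidic dione.

Step 11
Reactants: 16 (4R,6R)-4-hydroxy-6-(prop-2-en-1-yl)-4-[(2S)-1-(3,4,5-trimethoxyphenyl)propan-2-yl]cyclohexane-1,3-dione
Product: 18 (6R,7aR)-6-(prop-2-en-1-yl)-7a-[(2S)-1-(3,4,5-trimethoxyphenyl)propan-2-yl]-7,7a-dihydro-1,3-benzodioxol-5(6H)-one, via chloromethyl enol ether 17 (not isolated)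
Conditions: BrCH2Cl (5 equiv), Cs2CO3 (3 equiv), DMF, 60 °C
Reagents that add atoms: bromochloromethane ClCBr
Why: Double Williamson-type O-alkylation, the methylenation used for catechols and diols: the cesium enolate of the dione displaces bromide to give 17, and the neighbouring tertiary hydroxyl then displaces chloride from this α-chloro ether in a 5-exo-tet closure that only the oxygen on C3a can reach. No stereocentre is touched and the carbonate base is too weak to epimerise C6.

## Compound list

1 | 1-(3,4,5-trimethoxyphenyl)propan-2-one | CC(=O)Cc1cc(OC)c(OC)c(OC)c1 | starting material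
2 | triethyl phosphonoacetate | CCOC(=O)CP(=O)(OCC)OCC | starting material
3 | ethyl (2E)-3-methyl-4-(3,4,5-trimethoxyphenyl)but-2-enoate | CCOC(=O)/C=C(\C)Cc1cc(OC)c(OC)c(OC)c1 | intermediate
4 | ethyl (3S)-3-methyl-4-(3,4,5-trimethoxyphenyl)butanoate | CCOC(=O)C[C@@H](C)Cc1cc(OC)c(OC)c(OC)c1 | intermediate
5 | (3S)-3-methyl-4-(3,4,5-trimethoxyphenyl)butanal | O=CC[C@@H](C)Cc1cc(OC)c(OC)c(OC)c1 | intermediate
6 | (3S)-3-methyl-2-methylidene-4-(3,4,5-trimethoxyphenyl)butanal | O=CC(=C)[C@@H](C)Cc1cc(OC)c(OC)c(OC)c1 | intermediate
7 | (2RS,4S)-4-methyl-3-methylidene-5-(3,4,5-trimethoxyphenyl)pentan-2-ol | CC(O)C(=C)[C@@H](C)Cc1cc(OC)c(OC)c(OC)c1 | intermediate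
8 | (4S)-4-methyl-3-methylidene-5-(3,4,5-trimethoxyphenyl)pentan-2-one | CC(=O)C(=C)[C@@H](C)Cc1cc(OC)c(OC)c(OC)c1 | intermediate
9 | pent-4-enal | C=CCCC=O | starting material
10 | (2R,4RS,5S)-4-acetyl-5-methyl-2-(prop-2-en-1-yl)-6-(3,4,5-trimethoxyphenyl)hexanal | C=CC[C@@H](C=O)CC(C(C)=O)[C@@H](C)Cc1cc(OC)c(OC)c(OC)c1 | intermediate (not isolated)
11 | (4R,6R)-4-(prop-2-en-1-yl)-6-[(2S)-1-(3,4,5-trimethoxyphenyl)propan-2-yl]cyclohex-2-en-1-one | C=CC[C@@H]1C[C@H]([C@@H](C)Cc2cc(OC)c(OC)c(OC)c2)C(=O)C=C1 | intermediate
12 | potassium (4R)-4-(prop-2-en-1-yl)-2-[(2S)-1-(3,4,5-trimethoxyphenyl)propan-2-yl]cyclohexa-1,5-dien-1-olate | C=CC[C@@H]1CC(=C([O-])C=C1)[C@@H](C)Cc2cc(OC)c(OC)c(OC)c2.[K+] | intermediate (not isolated)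
13 | (4R,6R)-6-hydroxy-4-(prop-2-en-1-yl)-6-[(2S)-1-(3,4,5-trimethoxyphenyl)propan-2-yl]cyclohex-2-en-1-one | C=CC[C@@H]1C[C@@](O)([C@@H](C)Cc2cc(OC)c(OC)c(OC)c2)C(=O)C=C1 | intermediate
14 | (2R,4R,5RS)-2-hydroxy-4-(prop-2-en-1-yl)-5-(4,4,5,5-tetramethyl-1,3,2-dioxaborolan-2-yl)-2-[(2S)-1-(3,4,5-trimethoxyphenyl)propan-2-yl]cyclohexan-1-one | C=CC[C@@H]1C[C@@](O)([C@@H](C)Cc2cc(OC)c(OC)c(OC)c2)C(=O)CC1B3OC(C)(C)C(C)(C)O3 | intermediate (not isolated)
15 | (2R,4R,5RS)-2,5-dihydroxy-4-(prop-2-en-1-yl)-2-[(2S)-1-(3,4,5-trimethoxyphenyl)propan-2-yl]cyclohexan-1-one | C=CC[C@@H]1C[C@@](O)([C@@H](C)Cc2cc(OC)c(OC)c(OC)c2)C(=O)CC1O | intermediate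
16 | (4R,6R)-4-hydroxy-6-(prop-2-en-1-yl)-4-[(2S)-1-(3,4,5-trimethoxyphenyl)propan-2-yl]cyclohexane-1,3-dione | C=CC[C@@H]1C[C@@](O)([C@@H](C)Cc2cc(OC)c(OC)c(OC)c2)C(=O)CC1=O | intermediate
17 | (4R,6R)-3-(chloromethoxy)-4-hydroxy-6-(prop-2-en-1-yl)-4-[(2S)-1-(3,4,5-trimethoxyphenyl)propan-2-yl]cyclohex-2-en-1-one | C=CC[C@@H]1C[C@@](O)([C@@H](C)Cc2cc(OC)c(OC)c(OC)c2)C(OCCl)=CC1=O | intermediate (not isolated)
18 | (6R,7aR)-6-(prop-2-en-1-yl)-7a-[(2S)-1-(3,4,5-trimethoxyphenyl)propan-2-yl]-7,7a-dihydro-1,3-benzodioxol-5(6H)-one | C=CC[C@@H]1C[C@]2([C@@H](C)Cc3cc(OC)c(OC)c(OC)c3)OCOC2=CC1=O | target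

## Step count and least certain steps

Total step count: 11. Longest linear sequence: 11 steps (1 → 18); 9 enters at step 7.

**Step 7 (key step).** The conjugate addition is the most likely to stall, because the enamine has to attack a 1,1-disubstituted enone whose α-branch is a bulky secondary alkyl group. While it waits, 9 can condense with itself, and slow ring closure would let C6 of 10 lose configuration. Fallback, setting out from 8 and 9 and returning at 11: 9 is condensed with pyrrolidine (K2CO3, 0 °C) to 1-[(1E)-penta-1,4-dien-1-yl]pyrrolidine F1, which is heated with 8 in MeCN in a Stork enamine alkylation and then hydrolysed and cyclised with aqueous AcOH/NaOAc. C6 is not controlled in this variant, but since the side-chain centre is fixed the two products are diastereomers, 11 and (4S,6S)-4-(prop-2-en-1-yl)-6-[(2S)-1-(3,4,5-trimethoxyphenyl)propan-2-yl]cyclohex-2-en-1-one F2, to be separated by chromatography.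

**Step 8.** Facial discrimination on the planar C7a may be insufficient: the ring's preference for attack anti to the C6 substituent opposes the side-chain bias, and the oxidant has to overrule a small difference. Competing γ-deprotonation at C6 would in addition scramble that centre. Fallback, setting out from 11 and returning at 13: the potassium enolate is trapped with Et3SiCl to give triethyl{[(4R)-4-(prop-2-en-1-yl)-2-[(2S)-1-(3,4,5-trimethoxyphenyl)propan-2-yl]cyclohexa-1,5-dien-1-yl]oxy}silane F3, which is isolated. Its electron-rich enol ether double bond is then oxidised in a Shi epoxidation (fructose-derived ketone catalyst or its enantiomer, KHSO5, K2CO3, MeCN/dimethoxymethane/H2O, 0 °C), a Rubottom-type hydroxylation under catalyst control; loss of the silyl group on work-up should give 13.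

**Step 11.** The dione enolate is ambident: alkylation at C4 or at the oxygen on C5, followed by intermolecular bridging, can compete with alkylation at the oxygen on C3a. Fallback, setting out from 13 and returning at 18, with the bridging carbon attached to O1 first so that only the C3a oxygen can reach it:
- 13 is converted with MOMCl, iPr2NEt and nBu4NI (ClCH2CH2Cl, 60 °C) into (4R,6R)-6-(methoxymethoxy)-4-(prop-2-en-1-yl)-6-[(2S)-1-(3,4,5-trimethoxyphenyl)propan-2-yl]cyclohex-2-en-1-one F4.
- Conjugate borylation and oxidation as in step 9 pass through (2R,4R,5RS)-2-(methoxymethoxy)-4-(prop-2-en-1-yl)-5-(4,4,5,5-tetramethyl-1,3,2-dioxaborolan-2-yl)-2-[(2S)-1-(3,4,5-trimethoxyphenyl)propan-2-yl]cyclohexan-1-one F5 to (2R,4R,5RS)-5-hydroxy-2-(methoxymethoxy)-4-(prop-2-en-1-yl)-2-[(2S)-1-(3,4,5-trimethoxyphenyl)propan-2-yl]cyclohexan-1-one F6.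
- IBX gives (4R,6R)-4-(methoxymethoxy)-6-(prop-2-en-1-yl)-4-[(2S)-1-(3,4,5-trimethoxyphenyl)propan-2-yl]cyclohexane-1,3-dione F7.
- Me2BBr (CH2Cl2, −78 °C) converts the acetal into (4R,6R)-4-(bromomethoxy)-6-(prop-2-en-1-yl)-4-[(2S)-1-(3,4,5-trimethoxyphenyl)propan-2-yl]cyclohexane-1,3-dione F8, and iPr2NEt then lets the enol oxygen on C3a close the ring to 18.

**Step 2 (with step 1).** Enantiopurity may erode, because the E and Z enoates lead to opposite enantiomers and incomplete separation, or migration of the double bond toward the arene, feeds the wrong isomer into the reduction. Fallback, setting out from 3 used as the E/Z mixture and returning at 5: iBu2AlH (CH2Cl2, −78 °C) gives 3-methyl-4-(3,4,5-trimethoxyphenyl)but-2-en-1-ol F9, and MnO2 gives 3-methyl-4-(3,4,5-trimethoxyphenyl)but-2-enal F10. An iminium-catalysed transfer hydrogenation (the appropriate enantiomer of 2-tert-butyl-3-methylimidazolidin-4-one as its trichloroacetate salt, Hantzsch ester, CHCl3, −30 °C) then reduces the enal; it is convergent in alkene geometry because the iminium isomers interconvert.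

## Further compounds

F1 | step 7 | 1-[(1E)-penta-1,4-dien-1-yl]pyrrolidine | C=CC/C=C/N1CCCC1
F2 | step 7 | (4S,6S)-4-(prop-2-en-1-yl)-6-[(2S)-1-(3,4,5-trimethoxyphenyl)propan-2-yl]cyclohex-2-en-1-one | C=CC[C@H]1C[C@@H]([C@@H](C)Cc2cc(OC)c(OC)c(OC)c2)C(=O)C=C1
F3 | step 8 | triethyl{[(4R)-4-(prop-2-en-1-yl)-2-[(2S)-1-(3,4,5-trimethoxyphenyl)propan-2-yl]cyclohexa-1,5-dien-1-yl]oxy}silane | C=CC[C@@H]1CC(=C(O[Si](CC)(CC)CC)C=C1)[C@@H](C)Cc2cc(OC)c(OC)c(OC)c2
F4 | step 11 | (4R,6R)-6-(methoxymethoxy)-4-(prop-2-en-1-yl)-6-[(2S)-1-(3,4,5-trimethoxyphenyl)propan-2-yl]cyclohex-2-en-1-one | C=CC[C@@H]1C[C@@](OCOC)([C@@H](C)Cc2cc(OC)c(OC)c(OC)c2)C(=O)C=C1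
F5 | step 11 | (2R,4R,5RS)-2-(methoxymethoxy)-4-(prop-2-en-1-yl)-5-(4,4,5,5-tetramethyl-1,3,2-dioxaborolan-2-yl)-2-[(2S)-1-(3,4,5-trimethoxyphenyl)propan-2-yl]cyclohexan-1-one | C=CC[C@@H]1C[C@@](OCOC)([C@@H](C)Cc2cc(OC)c(OC)c(OC)c2)C(=O)CC1B3OC(C)(C)C(C)(C)O3
F6 | step 11 | (2R,4R,5RS)-5-hydroxy-2-(methoxymethoxy)-4-(prop-2-en-1-yl)-2-[(2S)-1-(3,4,5-trimethoxyphenyl)propan-2-yl]cyclohexan-1-one | C=CC[C@@H]1C[C@@](OCOC)([C@@H](C)Cc2cc(OC)c(OC)c(OC)c2)C(=O)CC1O
F7 | step 11 | (4R,6R)-4-(methoxymethoxy)-6-(prop-2-en-1-yl)-4-[(2S)-1-(3,4,5-trimethoxyphenyl)propan-2-yl]cyclohexane-1,3-dione | C=CC[C@@H]1C[C@@](OCOC)([C@@H](C)Cc2cc(OC)c(OC)c(OC)c2)C(=O)CC1=O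
F8 | step 11 | (4R,6R)-4-(bromomethoxy)-6-(prop-2-en-1-yl)-4-[(2S)-1-(3,4,5-trimethoxyphenyl)propan-2-yl]cyclohexane-1,3-dione | C=CC[C@@H]1C[C@@](OCBr)([C@@H](C)Cc2cc(OC)c(OC)c(OC)c2)C(=O)CC1=O
F9 | step 2 | 3-methyl-4-(3,4,5-trimethoxyphenyl)but-2-en-1-ol (E/Z mixture) | OCC=C(C)Cc1cc(OC)c(OC)c(OC)c1
F10 | step 2 | 3-methyl-4-(3,4,5-trimethoxyphenyl)but-2-enal (E/Z mixture) | O=CC=C(C)Cc1cc(OC)c(OC)c(OC)c1
A1 | alternative 1 | 4-hydroxy-4-[(2S)-1-(3,4,5-trimethoxyphenyl)propan-2-yl]cyclohexa-2,5-dien-1-one (para-quinol) | O=C1C=CC(O)([C@@H](C)Cc2cc(OC)c(OC)c(OC)c2)C=C1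
A2 | alternative 1 | cis-fused 7a-[(2S)-1-(3,4,5-trimethoxyphenyl)propan-2-yl]-3a,4-dihydro-1,3-benzodioxol-5(7aH)-one | O=C1C=C[C@]2([C@@H](C)Cc3cc(OC)c(OC)c(OC)c3)OCO[C@@H]2C1
A3 | alternative 2 | methyl (2E)-4-{cis-5-(2-oxoethyl)-4-[(2S)-1-(3,4,5-trimethoxyphenyl)propan-2-yl]-1,3-dioxolan-4-yl}but-2-enoate | COC(=O)/C=C/C[C@]1([C@@H](C)Cc2cc(OC)c(OC)c(OC)c2)OCO[C@@H]1CC=O
A4 | alternative 2 | methyl 2-{cis-fused 5-oxo-7a-[(2S)-1-(3,4,5-trimethoxyphenyl)propan-2-yl]hexahydro-1,3-benzodioxol-6-yl}acetate | COC(=O)C[C@@H]1C[C@]2([C@@H](C)Cc3cc(OC)c(OC)c(OC)c3)OCO[C@@H]2CC1=O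
A5 | alternative 3 | (4S)-2,2-dimethoxy-4-methyl-5-(3,4,5-trimethoxyphenyl)pentan-3-one | COC(C)(OC)C(=O)[C@@H](C)Cc1cc(OC)c(OC)c(OC)c1
A6 | alternative 3 | methyl 2-methylidenepent-4-enoate | C=CCC(=C)C(=O)OC
A7 | alternative 3 | 5-(1,1-dimethoxyethyl)-3-(prop-2-en-1-yl)-5-[(2S)-1-(3,4,5-trimethoxyphenyl)propan-2-yl]oxolan-2-one (relay lactone) | C=CC[C@@H]1C[C@](C(C)(OC)OC)([C@@H](C)Cc2cc(OC)c(OC)c(OC)c2)OC1=O
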